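Both tetralone units are γ-hydroxy aryl ketones: the C4 carbinol and the C1 carbonyl of each cyclohexanone ring hang on the neighbouring benzo carbons C4a and C8a. Each ring is therefore cut at C1–C8a and stored as a γ-aryl-γ-butyrolactone in which O4 carries the C1 acyl group. The key step, a twofold halogen–lithium exchange on a bis-lactone dihalide, shifts both acyl groups from O4 to the lithiated C8a (Parham cyclisation, anionic homo-Fries shift); in unit B the carbanion sits between C4a and the C8 oxygen. One operation closes both cyclohexanone rings, frees both carbinols and leaves the three stereocentres untouched. The precursor comes from an anti-selective asymmetric allylation.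

Key step: step 14

Remark: each half is numbered as a 1-tetralone (C1 carbonyl, C4 carbinol, C4a and C8a at the ring fusion); unit A is the 3-aryl-4,5-dihydroxy-7-methyl half, unit B the 4,8-dihydroxy-6-methyl half bonded through C7 to C3 of unit A; the target is read as (3R,4S) in unit A (aryl and 4-OH cis) and (4R) in unit B; 1, 6 and 14 are assumed to be purchased.

Step 1
Reactants: 1 3-hydroxy-5-methylbenzaldehyde
Product: 2 3-(methoxymethoxy)-5-methylbenzaldehyde
Conditions: MOMCl, i-Pr2NEt, CH2Cl2, 0 °C → rt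
Reagents that add atoms: chloromethyl methyl ether, COCCl
Why: O-alkylation of the phenol gives the MOM ether, which should tolerate organolithiums and act as an ortho-directing group in step 2.

Step 2
Reactants: 2 3-(methoxymethoxy)-5-methylbenzaldehyde
Product: 5 2-iodo-3-(methoxymethoxy)-5-methylbenzaldehyde, via lithium α-amino alkoxide 3 (not isolated), via ortho-lithiated α-amino alkoxide 4 (not isolated)
Conditions: LiN(Me)CH2CH2NMe2, THF, −20 °C; n-BuLi, −20 °C; I2, −78 °C → rt; aq. NH4Cl
Reagents that add atoms: iodine, II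
Why: Directed ortho-metalation with the aldehyde masked in situ as an α-amino alkoxide; this group and the MOM ether cooperate, so lithiation should occur at the carbon between them, and iodine traps the aryllithium.

Step 3
Reactants: 5 2-iodo-3-(methoxymethoxy)-5-methylbenzaldehyde; 6 methyl acrylate
Product: 7 methyl 4-[2-iodo-3-(methoxymethoxy)-5-methylphenyl]-4-oxobutanoate
Conditions: 3-benzyl-5-(2-hydroxyethyl)-4-methylthiazolium chloride (20 mol%), Et3N, DMF, 70 °C
Reagents that add atoms: none
Why: Stetter reaction, in which the thiazolium-derived acyl anion equivalent of the aldehyde adds to the acrylate to give the 1,4-dicarbonyl compound.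

Step 4
Reactants: 7 methyl 4-[2-iodo-3-(methoxymethoxy)-5-methylphenyl]-4-oxobutanoate
Product: 9 (5R)-5-(3-hydroxy-2-iodo-5-methylphenyl)oxolan-2-one, via hydroxy ester 8 (not isolated)
Conditions: RuCl(p-cymene)[(R,R)-TsDPEN] (1 mol%), HCO2H/Et3N (5:2), DMF, 40 °C; then HCl (3 M in MeOH), 50 °C
Reagents that add atoms: none
Why: Noyori-type asymmetric transfer hydrogenation of the aryl ketone, where the (R,R)-catalyst should give the (R)-carbinol that becomes C4 of unit B; acid then closes the γ-lactone and removes the phenolic MOM group by acetal exchange.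

Step 5
Reactants: 9 (5R)-5-(3-hydroxy-2-iodo-5-methylphenyl)oxolan-2-one
Product: 10 2-hydroxy-3-iodo-6-methyl-4-[(2R)-5-oxooxolan-2-yl]benzaldehyde
Conditions: MgCl2, Et3N, (CH2O)n, MeCN, reflux; aq. HCl work-up
Reagents that add atoms: formaldehyde (from paraformaldehyde), C=O
Why: Magnesium-mediated ortho-formylation of the phenol; the only free ortho carbon is the one between OH and methyl, because the other carries iodine, and a second equivalent of formaldehyde oxidises the benzylic alkoxide to the aldehyde.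

Step 6
Reactants: 10 2-hydroxy-3-iodo-6-methyl-4-[(2R)-5-oxooxolan-2-yl]benzaldehyde
Product: 11 3-iodo-2-(methoxymethoxy)-6-methyl-4-[(2R)-5-oxooxolan-2-yl]benzaldehyde
Conditions: MOMCl, i-Pr2NEt, CH2Cl2, 0 °C → reflux
Reagents that add atoms: chloromethyl methyl ether, COCCl
Why: O-alkylation of the chelated phenol; the MOM ether cannot migrate to a neighbouring alkoxide in step 7 and survives the organometallic steps.

Step 7
Reactants: 11 3-iodo-2-(methoxymethoxy)-6-methyl-4-[(2R)-5-oxooxolan-2-yl]benzaldehyde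
Product: 12 (5R)-5-[4-(1-hydroxyprop-2-en-1-yl)-2-iodo-3-(methoxymethoxy)-5-methylphenyl]oxolan-2-one (both carbinol epimers)
Conditions: CH2=CHMgBr (1.1 equiv), THF, −78 °C; aq. NH4Cl
Reagents that add atoms: vinylmagnesium bromide, C=C[Mg]Br
Why: Grignard 1,2-addition, expected to be chemoselective for the aldehyde over the lactone at −78 °C; the new carbinol centre is lost in step 8.

Step 8
Reactants: 12 (5R)-5-[4-(1-hydroxyprop-2-en-1-yl)-2-iodo-3-(methoxymethoxy)-5-methylphenyl]oxolan-2-one
Product: 13 (5R)-5-{4-[(1E)-3-bromoprop-1-en-1-yl]-2-iodo-3-(methoxymethoxy)-5-methylphenyl}oxolan-2-one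
Conditions: PBr3 (0.4 equiv), pyridine (cat.), Et2O, −10 → 0 °C
Reagents that add atoms: phosphorus tribromide, BrP(Br)Br
Why: Bromination of the aryl vinyl carbinol with allylic transposition (SN2′ or ion-pair return) should give the conjugated (E)-cinnamyl bromide as the thermodynamic product.

Step 9
Reactants: 14 3-bromo-5-methylphenol
Product: 15 1-bromo-3-(methoxymethoxy)-5-methylbenzene
Conditions: MOMCl, i-Pr2NEt, CH2Cl2, 0 °C → rt
Reagents that add atoms: chloromethyl methyl ether, COCCl
Why: O-alkylation of the phenol installs the directing and protecting group for unit A.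

Step 10
Reactants: 15 1-bromo-3-(methoxymethoxy)-5-methylbenzene
Product: 18 2-bromo-6-(methoxymethoxy)-4-methylbenzaldehyde, via aryllithium 16 (not isolated), via lithium hemiaminal alkoxide 17 (not isolated)
Conditions: LiN(i-Pr)2, THF, −78 °C; DMF, −78 → 0 °C; aq. NH4Cl
Reagents that add atoms: N,N-dimethylformamide, CN(C)C=O
Why: Directed ortho-lithiation at the most acidic C–H, between bromine and the MOM ether, kept at −78 °C to avoid aryne formation, followed by formylation with DMF.

Step 11
Reactants: 13 (5R)-5-{4-[(1E)-3-bromoprop-1-en-1-yl]-2-iodo-3-(methoxymethoxy)-5-methylphenyl}oxolan-2-one; 18 2-bromo-6-(methoxymethoxy)-4-methylbenzaldehyde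
Product: 20 (5R)-5-{4-[(3R,4S)-4-[2-bromo-6-(methoxymethoxy)-4-methylphenyl]-4-hydroxybut-1-en-3-yl]-2-iodo-3-(methoxymethoxy)-5-methylphenyl}oxolan-2-one, via trimethylsilyl ether 19 (not isolated)
Conditions: CrCl2 (10 mol%), 3,6-di-tert-butyl-1,8-bis[(4S)-4-isopropyl-4,5-dihydro-1,3-oxazol-2-yl]-9H-carbazole (12 mol%), i-Pr2NEt, Mn, TMSCl, THF, 0 °C → rt; then aq. citric acid
Reagents that add atoms: none
Why: Catalytic asymmetric Nozaki–Hiyama–Kishi allylation, in which the (E)-γ-aryl allylchromium should add through its γ-carbon in a closed chair transition state (anti, C3 aryl against C4 oxygen of unit A) while the chiral chromium complex selects the aldehyde face to set (3R,4S) (the mirror-image ligand would be taken if its sense were opposite); without nickel the aryl halides and the lactone should stay intact.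

Step 12
Reactants: 20 (5R)-5-{4-[(3R,4S)-4-[2-bromo-6-(methoxymethoxy)-4-methylphenyl]-4-hydroxybut-1-en-3-yl]-2-iodo-3-(methoxymethoxy)-5-methylphenyl}oxolan-2-one
Product: 22 (5R)-5-{4-[(1S,2R)-1-[2-bromo-6-(methoxymethoxy)-4-methylphenyl]-1,4-dihydroxybutan-2-yl]-2-iodo-3-(methoxymethoxy)-5-methylphenyl}oxolan-2-one, via B-alkyl-9-borabicyclononane 21 (not isolated)
Conditions: 9-BBN (3 equiv), THF, 0 °C → rt; then H2O2 (30%), aq. NaOH, 0 °C; acidify to pH 4
Reagents that add atoms: hydrogen peroxide, OO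
Why: Anti-Markovnikov hydroboration of the terminal alkene and oxidation with retention gives the primary alcohol that becomes C1 of unit A; 9-BBN should not reduce the lactone or touch the aryl halides.

Step 13
Reactants: 22 (5R)-5-{4-[(1S,2R)-1-[2-bromo-6-(methoxymethoxy)-4-methylphenyl]-1,4-dihydroxybutan-2-yl]-2-iodo-3-(methoxymethoxy)-5-methylphenyl}oxolan-2-one
Product: 24 (4R,5S)-5-[2-bromo-6-(methoxymethoxy)-4-methylphenyl]-4-{3-iodo-2-(methoxymethoxy)-6-methyl-4-[(2R)-5-oxooxolan-2-yl]phenyl}oxolan-2-one, via lactol 23 (not isolated)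
Conditions: TEMPO (20 mol%), PhI(OAc)2 (2.5 equiv), CH2Cl2, rt
Reagents that add atoms: none
Why: Oxoammonium oxidation is selective for the primary alcohol; the aldehyde is trapped by the hindered benzylic hydroxyl as a lactol and oxidised on to the trans-4,5-diaryl γ-lactone (oxidative lactonisation of a 1,4-diol).

Step 14
Reactants: 24 (4R,5S)-5-[2-bromo-6-(methoxymethoxy)-4-methylphenyl]-4-{3-iodo-2-(methoxymethoxy)-6-methyl-4-[(2R)-5-oxooxolan-2-yl]phenyl}oxolan-2-one
Product: 27 (3R,4S)-4-hydroxy-3-[(5R)-5-hydroxy-1-(methoxymethoxy)-3-methyl-8-oxo-5,6,7,8-tetrahydronaphthalen-2-yl]-5-(methoxymethoxy)-7-methyl-3,4-dihydronaphthalen-1(2H)-one, via bis(aryllithium) 25 (not isolated), via dilithium dialkoxide 26 (not isolated)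
Conditions: t-BuLi (4.4 equiv), THF/Et2O, −100 °C, 24 added to the base; −78 °C; AcOH
Reagents that add atoms: none
Why: Twofold halogen–lithium exchange (C–I on ring B, C–Br on ring A) gives the bis(aryllithium) 25, in which each carbanion sits ortho to the carbon that bears a lactone and attacks that lactone carbonyl; collapse of the bridged hemiketal alkoxide breaks the acyl–oxygen bond, so the acyl group moves from O4 to C8a and the carbinol is released as its alkoxide. The closest known reaction types are the Parham cyclisation of ortho-haloaryl esters and the anionic homo-Fries (1,4 O→C acyl) rearrangement of ortho-lithiated benzyl esters. Each cyclohexanone ring closes by 6-exo-trig attack of the aryllithium on the lactone carbonyl, forming C1–C8a of unit B and the corresponding C1–C8a bond of unit A. No stereocentre is formed: C4 of unit B and C3 and C4 of unit A keep the configurations set in steps 4 and 11 because only acyl–oxygen bonds break, and the trans-lactone of unit A becomes the cis-3-aryl-4-hydroxy tetralone. The step needs exchange to outrun addition of t-BuLi to the lactones (very low temperature, inverse addition, fast iodine– and bromine–lithium exchange) and needs each aryllithium to reach only its own lactone, which geometry secures because only these six-membered closures are possible. The position of ring closure in unit B, between C4a and the C8 oxygen, is fixed by the place of the iodine.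

Step 15
Reactants: 27 (3R,4S)-4-hydroxy-3-[(5R)-5-hydroxy-1-(methoxymethoxy)-3-methyl-8-oxo-5,6,7,8-tetrahydronaphthalen-2-yl]-5-(methoxymethoxy)-7-methyl-3,4-dihydronaphthalen-1(2H)-one
Product: 28 (3R,4S)-4,5-dihydroxy-3-[(5R)-1,5-dihydroxy-3-methyl-8-oxo-5,6,7,8-tetrahydronaphthalen-2-yl]-7-methyl-3,4-dihydronaphthalen-1(2H)-one
Conditions: aq. HCl (2 M), THF, 0 °C → rt
Reagents that add atoms: none
Why: Mild acid hydrolysis of the two phenolic MOM acetals, which should cleave faster than the benzylic carbinols ionise.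

Compound list
1 | 3-hydroxy-5-methylbenzaldehyde | Cc1cc(O)cc(C=O)c1 | starting material
2 | 3-(methoxymethoxy)-5-methylbenzaldehyde | COCOc1cc(C)cc(C=O)c1 | intermediate
3 | lithium α-amino alkoxide of 2 | COCOc1cc(C)cc(C(O[Li])N(C)CCN(C)C)c1 | intermediate (not isolated)
4 | ortho-lithiated α-amino alkoxide | COCOc1cc(C)cc(C(O[Li])N(C)CCN(C)C)c1[Li] | intermediate (not isolated)
5 | 2-iodo-3-(methoxymethoxy)-5-methylbenzaldehyde | COCOc1cc(C)cc(C=O)c1I | intermediate
6 | methyl acrylate | C=CC(=O)OC | starting material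
7 | methyl 4-[2-iodo-3-(methoxymethoxy)-5-methylphenyl]-4-oxobutanoate | COCOc1cc(C)cc(C(=O)CCC(=O)OC)c1I | intermediate
8 | methyl (4R)-4-hydroxy-4-[2-iodo-3-(methoxymethoxy)-5-methylphenyl]butanoate | COCOc1cc(C)cc([C@H](O)CCC(=O)OC)c1I | intermediate (not isolated)
9 | (5R)-5-(3-hydroxy-2-iodo-5-methylphenyl)oxolan-2-one | Cc1cc(O)c(I)c(c1)[C@H]1CCC(=O)O1 | intermediate
10 | 2-hydroxy-3-iodo-6-methyl-4-[(2R)-5-oxooxolan-2-yl]benzaldehyde | Cc1cc([C@H]2CCC(=O)O2)c(I)c(O)c1C=O | intermediate
11 | 3-iodo-2-(methoxymethoxy)-6-methyl-4-[(2R)-5-oxooxolan-2-yl]benzaldehyde | COCOc1c(I)c([C@H]2CCC(=O)O2)cc(C)c1C=O | intermediate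
12 | (5R)-5-[4-(1-hydroxyprop-2-en-1-yl)-2-iodo-3-(methoxymethoxy)-5-methylphenyl]oxolan-2-one | COCOc1c(I)c([C@H]2CCC(=O)O2)cc(C)c1C(O)C=C | intermediate
13 | (5R)-5-{4-[(1E)-3-bromoprop-1-en-1-yl]-2-iodo-3-(methoxymethoxy)-5-methylphenyl}oxolan-2-one | COCOc1c(I)c([C@H]2CCC(=O)O2)cc(C)c1/C=C/CBr | intermediate
14 | 3-bromo-5-methylphenol | Cc1cc(O)cc(Br)c1 | starting material
15 | 1-bromo-3-(methoxymethoxy)-5-methylbenzene | COCOc1cc(C)cc(Br)c1 | intermediate
16 | 2-bromo-6-(methoxymethoxy)-4-methylphenyllithium | COCOc1cc(C)cc(Br)c1[Li] | intermediate (not isolated)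
17 | lithium hemiaminal alkoxide from 16 and DMF | COCOc1cc(C)cc(Br)c1C(O[Li])N(C)C | intermediate (not isolated)
18 | 2-bromo-6-(methoxymethoxy)-4-methylbenzaldehyde | COCOc1cc(C)cc(Br)c1C=O | intermediate
19 | trimethylsilyl ether of 20 | C=C[C@H](c1c(C)cc([C@H]2CCC(=O)O2)c(I)c1OCOC)[C@H](O[Si](C)(C)C)c1c(Br)cc(C)cc1OCOC | intermediate (not isolated)
20 | (5R)-5-{4-[(3R,4S)-4-[2-bromo-6-(methoxymethoxy)-4-methylphenyl]-4-hydroxybut-1-en-3-yl]-2-iodo-3-(methoxymethoxy)-5-methylphenyl}oxolan-2-one | C=C[C@H](c1c(C)cc([C@H]2CCC(=O)O2)c(I)c1OCOC)[C@H](O)c1c(Br)cc(C)cc1OCOC | intermediate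
21 | B-alkyl-9-borabicyclo[3.3.1]nonane from 20 (hydroxyl drawn free) | B1(CC[C@H](c2c(C)cc([C@H]3CCC(=O)O3)c(I)c2OCOC)[C@H](O)c2c(Br)cc(C)cc2OCOC)C2CCCC1CCC2 | intermediate (not isolated)
22 | (5R)-5-{4-[(1S,2R)-1-[2-bromo-6-(methoxymethoxy)-4-methylphenyl]-1,4-dihydroxybutan-2-yl]-2-iodo-3-(methoxymethoxy)-5-methylphenyl}oxolan-2-one | OCC[C@H](c1c(C)cc([C@H]2CCC(=O)O2)c(I)c1OCOC)[C@H](O)c1c(Br)cc(C)cc1OCOC | intermediate
23 | lactol of unit A (2-hydroxyoxolane) | OC1C[C@H](c2c(C)cc([C@H]3CCC(=O)O3)c(I)c2OCOC)[C@@H](c2c(Br)cc(C)cc2OCOC)O1 | intermediate (not isolated)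
24 | (4R,5S)-5-[2-bromo-6-(methoxymethoxy)-4-methylphenyl]-4-{3-iodo-2-(methoxymethoxy)-6-methyl-4-[(2R)-5-oxooxolan-2-yl]phenyl}oxolan-2-one | O=C1C[C@H](c2c(C)cc([C@H]3CCC(=O)O3)c(I)c2OCOC)[C@@H](c2c(Br)cc(C)cc2OCOC)O1 | intermediate
25 | bis(aryllithium) from 24 | O=C1C[C@H](c2c(C)cc([C@H]3CCC(=O)O3)c([Li])c2OCOC)[C@@H](c2c([Li])cc(C)cc2OCOC)O1 | intermediate (not isolated)
26 | dilithium dialkoxide of 27 | Cc1cc(OCOC)c2c(c1)C(=O)C[C@H](c1c(C)cc3c(c1OCOC)C(=O)CC[C@H]3O[Li])[C@@H]2O[Li] | intermediate (not isolated)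
27 | (3R,4S)-4-hydroxy-3-[(5R)-5-hydroxy-1-(methoxymethoxy)-3-methyl-8-oxo-5,6,7,8-tetrahydronaphthalen-2-yl]-5-(methoxymethoxy)-7-methyl-3,4-dihydronaphthalen-1(2H)-one | Cc1cc(OCOC)c2c(c1)C(=O)C[C@H](c1c(C)cc3c(c1OCOC)C(=O)CC[C@H]3O)[C@@H]2O | intermediate
28 | (3R,4S)-4,5-dihydroxy-3-[(5R)-1,5-dihydroxy-3-methyl-8-oxo-5,6,7,8-tetrahydronaphthalen-2-yl]-7-methyl-3,4-dihydronaphthalen-1(2H)-one | Cc1cc(O)c2c(c1)C(=O)C[C@H](c1c(C)cc3c(c1O)C(=O)CC[C@H]3O)[C@@H]2O | target

Total step count: 15. Longest linear sequence: 13 steps (steps 1–8 and 11–15, starting from 1).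

Steps most likely to fail

Step 14. The alkyllithium may add to a lactone carbonyl before exchange is complete, or one aryllithium may be protonated by an enolisable carbonyl group before it cyclises, so that halogen is lost without ring closure. The fallback sets out from 24 and opens both rings before the acyl transfer. Me(MeO)NH·HCl with AlMe3 in CH2Cl2 at 0 °C should open both lactones to the bis(N-methoxy-N-methylamide) diol F1. Et3SiCl and imidazole would cap both carbinols as the bis(triethylsilyl) ether F2. A Parham cyclisation of F2 on the two open-chain Weinreb amides (t-BuLi, THF, −78 °C) would give the protected diketone F3. Aqueous HCl in MeOH/THF would remove the silyl and MOM groups together, and the route is rejoined at 28.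

Step 11. Both partners are di-ortho-substituted, so the allylchromium may react through its α-carbon (linear isomer), conversion may stall, or facial selectivity may be poor. The fallback sets out from 11 and moves the stereocontrol to an allylboration. A boron-Wittig reaction of 11 with CH2(Bpin)2 and lithium tetramethylpiperidide should give the (E)-alkenyl boronate F4. Matteson homologation (ICH2Cl, n-BuLi, −100 °C, in situ) would convert it into the (E)-γ-aryl allyl boronate F5. Addition of F5 to aldehyde 18 under catalysis by the chiral phosphoric acid 3,3′-bis(2,4,6-triisopropylphenyl)-1,1′-binaphthyl-2,2′-diyl hydrogen phosphate (the enantiomer that delivers the 3R,4S alcohol) proceeds through a closed chair transition state and should return the anti adduct 20.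

Step 3. The ortho-iodo aldehyde may form the acyl anion equivalent slowly, so that self-condensation of the aldehyde or catalyst decay wins over conjugate addition. The fallback sets out from 5 and builds the same carbon chain by carbonyl addition. Asymmetric addition of methyl propiolate (Me2Zn, ProPhenol ligand, toluene) should give the γ-hydroxy ynoate F6 with the carbinol centre already set. Diimide reduction of the triple bond (2-nitrobenzenesulfonohydrazide, Et3N) would give the hydroxy ester 8, which the acid stage of step 4 converts into 9.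

Further compounds
F1 | step 14 | (3R,4S)-4-[2-bromo-6-(methoxymethoxy)-4-methylphenyl]-4-hydroxy-3-{4-[(1R)-1-hydroxy-4-[methoxy(methyl)amino]-4-oxobutyl]-3-iodo-2-(methoxymethoxy)-6-methylphenyl}-N-methoxy-N-methylbutanamide | CON(C)C(=O)C[C@H](c1c(C)cc([C@H](O)CCC(=O)N(C)OC)c(I)c1OCOC)[C@H](O)c1c(Br)cc(C)cc1OCOC
F2 | step 14 | bis(triethylsilyl) ether of F1 | CON(C)C(=O)C[C@H](c1c(C)cc([C@H](O[Si](CC)(CC)CC)CCC(=O)N(C)OC)c(I)c1OCOC)[C@H](O[Si](CC)(CC)CC)c1c(Br)cc(C)cc1OCOC
F3 | step 14 | bis(triethylsilyl) ether of 27 | Cc1cc(OCOC)c2c(c1)C(=O)C[C@H](c1c(C)cc3c(c1OCOC)C(=O)CC[C@H]3O[Si](CC)(CC)CC)[C@@H]2O[Si](CC)(CC)CC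
F4 | step 11 | (5R)-5-{2-iodo-3-(methoxymethoxy)-5-methyl-4-[(E)-2-(4,4,5,5-tetramethyl-1,3,2-dioxaborolan-2-yl)ethenyl]phenyl}oxolan-2-one | COCOc1c(I)c([C@H]2CCC(=O)O2)cc(C)c1/C=C/B1OC(C)(C)C(C)(C)O1
F5 | step 11 | (5R)-5-{2-iodo-3-(methoxymethoxy)-5-methyl-4-[(1E)-3-(4,4,5,5-tetramethyl-1,3,2-dioxaborolan-2-yl)prop-1-en-1-yl]phenyl}oxolan-2-one | COCOc1c(I)c([C@H]2CCC(=O)O2)cc(C)c1/C=C/CB1OC(C)(C)C(C)(C)O1
F6 | step 3 | methyl (4R)-4-hydroxy-4-[2-iodo-3-(methoxymethoxy)-5-methylphenyl]but-2-ynoate | COCOc1cc(C)cc([C@H](O)C#CC(=O)OC)c1I
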